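The carbonyl carbon C1 stands alone between C1' of ring A (the 2,6-dihydroxyphenyl ring) and the primary methylene C2 of the eight-carbon tether to ring B (the 4-hydroxy-3-methoxyphenyl ring), so it can enter as carbon monoxide. A palladium-catalysed carbonylative Suzuki–Miyaura coupling joins an aryl iodide, CO and a primary alkylborane, forging both the C1'–C1 and the C1–C2 bond in a single flask; no ring is formed and no stereocentre arises. Its partners are benzyl-protected: 1,3-bis(benzyloxy)-2-iodobenzene and the B-(8-aryloctyl)-9-BBN generated in the same flask from a ring B oct-7-enyl arene. A single hydrogenolysis then frees all three phenols.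

Key step: step 4

Remark: the target has no stereocentre, so no configuration has to be set; chain atoms are numbered C1 (carbonyl) to C9 (benzylic carbon on ring B).

Step 1
Reactants: 1 2-iodobenzene-1,3-diol
Product: 2 1,3-bis(benzyloxy)-2-iodobenzene
Conditions: BnBr (2.4 equiv), K2CO3 (3 equiv), DMF, 25→50 °C
Reagents that add atoms: benzyl bromide, BrCc1ccccc1
Why: Williamson ether synthesis, in which both phenoxides are O-alkylated by the reactive benzylic bromide while the aryl C–I bond is inert to carbonate in DMF.

Step 2
Reactants: 3 4-bromo-2-methoxyphenol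
Product: 4 1-(benzyloxy)-4-bromo-2-methoxybenzene
Conditions: BnBr (1.2 equiv), K2CO3 (1.5 equiv), DMF, 25 °C
Reagents that add atoms: benzyl bromide, BrCc1ccccc1
Why: Williamson O-benzylation masks the acidic phenol before the organozinc and borane steps and leaves the aryl bromide untouched.

Step 3
Reactants: 5 8-bromooct-1-ene; 6 zinc (dust); 4 1-(benzyloxy)-4-bromo-2-methoxybenzene
Product: 8 1-(benzyloxy)-2-methoxy-4-(oct-7-en-1-yl)benzene, via oct-7-en-1-ylzinc bromide 7 (not isolated)
Conditions: 6 (activated with 5 mol % BrCH2CH2Br and TMSCl), LiCl, THF, 50 °C; then 4, Pd(OAc)2 (2 mol %), SPhos (4 mol %), THF, 25→40 °C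
Reagents that add atoms: none
Why: Negishi cross-coupling, in which LiCl-assisted zinc insertion into the primary C–Br bond gives an alkylzinc bromide that transmetalates to the arylpalladium formed from 4, the bulky biaryl phosphine favouring reductive elimination over β-hydride elimination and the remote terminal alkene staying intact.

Step 4
Reactants: 8 1-(benzyloxy)-2-methoxy-4-(oct-7-en-1-yl)benzene; 9 9-borabicyclo[3.3.1]nonane (9-BBN-H); 2 1,3-bis(benzyloxy)-2-iodobenzene; 10 carbon monoxide
Product: 12 1-[2,6-bis(benzyloxy)phenyl]-9-[4-(benzyloxy)-3-methoxyphenyl]nonan-1-one, via B-alkyl-9-BBN borane 11 (not isolated)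
Conditions: 9 (0.5 M in THF, 1.3 equiv), THF, 0→25 °C; then 2, Pd(PPh3)4 (5 mol %), K3PO4 (3 equiv), 10 (1 atm, balloon), THF–toluene, 25→50 °C
Reagents that add atoms: none
Why: Anti-Markovnikov hydroboration of the terminal alkene of 8 by 9 places boron on the chain terminus and gives the primary B-alkyl-9-BBN 11, which is used as its solution. In the coupling, zerovalent palladium inserts into the C–I bond of 2, CO then inserts into the crowded aryl–palladium bond to give an aroyl complex of divalent palladium, the phosphate-activated borate delivers its primary alkyl group, and acyl–alkyl reductive elimination releases 12 and regenerates the catalyst. The closest known reaction type is the carbonylative Suzuki–Miyaura ketone synthesis from aryl iodides, CO at atmospheric pressure and B-alkyl-9-BBN reagents, of which this is a sterically demanding case. No ring is closed and no stereocentre is created. The selectivity required is carbonylative over direct coupling with uptake of exactly one CO; the two benzyloxy groups ortho to palladium hinder transmetalation at the aryl–palladium stage, whereas migration of the electron-rich aryl group to CO relieves that crowding, and without an amine-type nucleophile a second CO is not incorporated. The bicyclic framework of the borane passes on only the primary alkyl group, and reductive elimination from the acyl(alkyl)palladium complex should be faster than β-hydride elimination.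

Step 5
Reactants: 12 1-[2,6-bis(benzyloxy)phenyl]-9-[4-(benzyloxy)-3-methoxyphenyl]nonan-1-one
Product: 13 1-(2,6-dihydroxyphenyl)-9-(4-hydroxy-3-methoxyphenyl)nonan-1-one
Conditions: H2 (1 atm), 10% Pd/C, EtOAc–EtOH, 25 °C
Reagents that add atoms: none
Why: Catalytic hydrogenolysis cleaves the three aryl benzyl ethers, while the aryl methyl ether and the ketone, which is flanked by two ortho oxygens and hydrogen-bonded to the freed phenols, should persist under 1 atm of hydrogen in a neutral solvent.

Compound list
1 | 2-iodobenzene-1,3-diol | Oc1cccc(O)c1I | starting material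
2 | 1,3-bis(benzyloxy)-2-iodobenzene | Ic1c(OCc2ccccc2)cccc1OCc1ccccc1 | intermediate
3 | 4-bromo-2-methoxyphenol | COc1cc(Br)ccc1O | starting material
4 | 1-(benzyloxy)-4-bromo-2-methoxybenzene | COc1cc(Br)ccc1OCc1ccccc1 | intermediate
5 | 8-bromooct-1-ene | C=CCCCCCCBr | starting material
6 | zinc (dust) | [Zn] | starting material
7 | oct-7-en-1-ylzinc bromide (LiCl-complexed, in THF) | C=CCCCCCC[Zn]Br | intermediate (not isolated)
8 | 1-(benzyloxy)-2-methoxy-4-(oct-7-en-1-yl)benzene | C=CCCCCCCc1ccc(OCc2ccccc2)c(OC)c1 | intermediate
9 | 9-borabicyclo[3.3.1]nonane (9-BBN-H, commercial THF solution) | B1C2CCCC1CCC2 | starting material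
10 | carbon monoxide | [C-]#[O+] | starting material
11 | 9-{8-[4-(benzyloxy)-3-methoxyphenyl]octyl}-9-borabicyclo[3.3.1]nonane | COc1cc(CCCCCCCCB2C3CCCC2CCC3)ccc1OCc1ccccc1 | intermediate (not isolated)
12 | 1-[2,6-bis(benzyloxy)phenyl]-9-[4-(benzyloxy)-3-methoxyphenyl]nonan-1-one | O=C(CCCCCCCCc1ccc(OCc2ccccc2)c(OC)c1)c1c(OCc2ccccc2)cccc1OCc1ccccc1 | intermediate
13 | 1-(2,6-dihydroxyphenyl)-9-(4-hydroxy-3-methoxyphenyl)nonan-1-one | COc1cc(CCCCCCCCC(=O)c2c(O)cccc2O)ccc1O | target

Total step count: 5. Longest linear sequence: 4 steps (3 → 4 → 8 → 12 → 13, steps 2 to 5); the iodide branch (step 1) joins at step 4.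

Steps most likely to fail

Step 4. Oxidative addition and CO insertion at the doubly ortho-substituted iodide may be slow under a CO atmosphere. The result could be CO-free alkyl–aryl coupling, protodeiodination or β-hydride elimination from the alkylpalladium. The fallback sets out from 8 and 2 and makes the C1'–C1 bond by carbonyl addition. Linear-selective hydroformylation of 8 (Rh(acac)(CO)2, Xantphos, CO/H2 1:1, toluene, 80 °C) should give 9-[4-(benzyloxy)-3-methoxyphenyl]nonanal F1. Iodine–magnesium exchange on 2 (iPrMgCl·LiCl, THF, 0 °C) should give [2,6-bis(benzyloxy)phenyl]magnesium chloride F2. Its addition to F1 (THF, −20→25 °C, NH4Cl work-up) should give racemic 1-[2,6-bis(benzyloxy)phenyl]-9-[4-(benzyloxy)-3-methoxyphenyl]nonan-1-ol F3. Oxidation with Dess–Martin periodinane (CH2Cl2, NaHCO3, 25 °C) returns to the route at 12.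

Step 3. Zinc insertion into the unactivated bromide may be incomplete, and chain-walking through β-hydride elimination and reinsertion, migration of the terminal double bond, or slow oxidative addition to the electron-rich aryl bromide may erode the coupling. The fallback sets out from 4 and replaces the zinc reagent by a borane made from a diene. Octa-1,7-diene, used in large excess to suppress double hydroboration, is monohydroborated with 9 (THF, 0→25 °C) to 9-(oct-7-en-1-yl)-9-borabicyclo[3.3.1]nonane F4. B-alkyl Suzuki–Miyaura coupling of F4 with 4 (PdCl2(dppf), K3PO4, THF–DMF–H2O, 60 °C) returns to the route at 8.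

Step 5. Reduction of the aryl ketone followed by benzylic C–O hydrogenolysis, or stalling before the two hindered ring A ethers are cleaved, may compete with clean debenzylation. The fallback sets out from 12 and is non-reductive. BCl3 with pentamethylbenzene as a trap for the benzyl cation (CH2Cl2, −78 °C) is a Lewis-acid dealkylation that spares the aryl methyl ether and the ketone and leads directly to 13. No new compound lies on this way (F0).

Further compounds
F1 | step 4 | 9-[4-(benzyloxy)-3-methoxyphenyl]nonanal | O=CCCCCCCCCc1ccc(OCc2ccccc2)c(OC)c1
F2 | step 4 | [2,6-bis(benzyloxy)phenyl]magnesium chloride | Cl[Mg]c1c(OCc2ccccc2)cccc1OCc1ccccc1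
F3 | step 4 | racemic 1-[2,6-bis(benzyloxy)phenyl]-9-[4-(benzyloxy)-3-methoxyphenyl]nonan-1-ol | OC(CCCCCCCCc1ccc(OCc2ccccc2)c(OC)c1)c1c(OCc2ccccc2)cccc1OCc1ccccc1
F4 | step 3 | 9-(oct-7-en-1-yl)-9-borabicyclo[3.3.1]nonane | C=CCCCCCCB1C2CCCC1CCC2
F0 | step 5 | none | none
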